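**Plan**

- Retrosynthesis: the O1–C2 bond is cut first, opening ring C to a 2'-hydroxyaryl ketone whose ring B stands at the quinone oxidation level. Then the C4–C4a aryl–acyl bond is cut (lithiated ring A + α-methoxy Weinreb amide), then the C2–C1' bond (ring B Grignard reagent + methyl (R)-glycidate).
- Forward: ring B is joined to the three-carbon chain, O3 is methylated, the ester becomes a Weinreb amide, lithiated ring A is acylated, ring B is oxidised to the methoxyquinone, the phenol is freed, and ring C is closed last.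
- Enabling feature: ring B is a 2,5-dihydroxy-4-methoxyphenyl group (a hydroquinone) with O2' ortho to C1', the carbon that carries C2. At the quinone level C2–H is the γ-CH of the C5'=O enone, so prototropy gives an ortho-quinone methide (O=C2'–C1'=C2) that is electrophilic at C2, six atoms from the ring A phenol oxygen O1.
- Stereochemistry: C3 comes from methyl (R)-glycidate and is not touched afterwards. C2 is set in the ring closure under control of C3 (2,3-trans).

Key step: step 8

Remark: flavanone numbering is used (O1, C2, C3, C4 in ring C; C5 to C8 in ring A; C1' to C6' in ring B). The target is the 2,3-trans (2R,3R) isomer. 1-Bromo-2,4,5-trimethoxybenzene, methyl (R)-glycidate and 3,4,5-trimethoxyphenol are assumed to be commercial.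

**Step 1**
Reactants: 1 1-bromo-2,4,5-trimethoxybenzene; 2 methyl (2R)-oxirane-2-carboxylate (methyl (R)-glycidate)
Product: 4 methyl (2R)-2-hydroxy-3-(2,4,5-trimethoxyphenyl)propanoate, via aryl Grignard reagent 3 (not isolated)
Conditions: Mg, I2 (cat.), THF, reflux; then CuBr·SMe2 (10 mol %), 2, THF, −40 to −20 °C; then H2O
Reagents that add atoms: none
Why: Copper-catalysed opening of a terminal epoxide by an aryl Grignard reagent occurs at the unsubstituted CH2 carbon and, at low temperature, faster than addition to the ester, so the glycidate stereocenter (the future C3) is untouched and stays R.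

**Step 2**
Reactants: 4 methyl (2R)-2-hydroxy-3-(2,4,5-trimethoxyphenyl)propanoate
Product: 5 methyl (2R)-2-methoxy-3-(2,4,5-trimethoxyphenyl)propanoate
Conditions: MeI, Ag2O, 4 Å MS, MeCN, rt to 40 °C, dark
Reagents that add atoms: iodomethane, CI
Why: Purdie methylation (Ag2O, MeI) alkylates the secondary alcohol under non-basic conditions, so the ester α-stereocenter is not enolised.

**Step 3**
Reactants: 5 methyl (2R)-2-methoxy-3-(2,4,5-trimethoxyphenyl)propanoate
Product: 6 (2R)-N,2-dimethoxy-N-methyl-3-(2,4,5-trimethoxyphenyl)propanamide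
Conditions: MeNHOMe·HCl, iPrMgCl, THF, −20 °C
Reagents that add atoms: N,O-dimethylhydroxylamine hydrochloride, CNOC.Cl
Why: Weinreb amide formation by aminolysis of the ester with the chloromagnesium amide made in the flask is fast at −20 °C, where the α-methoxy stereocenter is not deprotonated.

**Step 4**
Reactants: 7 3,4,5-trimethoxyphenol
Product: 8 1,2,3-trimethoxy-5-(methoxymethoxy)benzene
Conditions: MOMCl, iPr2NEt, CH2Cl2, 0 °C to rt
Reagents that add atoms: chloromethyl methyl ether, COCCl
Why: O-alkylation of the phenol with MOMCl gives the acetal that later serves both as the directing group for lithiation and as the phenol protection.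

**Step 5**
Reactants: 8 1,2,3-trimethoxy-5-(methoxymethoxy)benzene; 6 (2R)-N,2-dimethoxy-N-methyl-3-(2,4,5-trimethoxyphenyl)propanamide
Product: 10 (2R)-2-methoxy-1-[2,3,4-trimethoxy-6-(methoxymethoxy)phenyl]-3-(2,4,5-trimethoxyphenyl)propan-1-one, via aryllithium 9 (not isolated)
Conditions: n-BuLi, THF, 0 °C to rt; then 6, −78 to 0 °C; then H2O
Reagents that add atoms: none
Why: Directed ortho-metalation of 8 can only take place at one of two equivalent positions, each flanked by OMOM and OMe, and the Weinreb ketone synthesis stops at the ketone through the chelated tetrahedral intermediate, with addition at −78 °C expected to outrun α-deprotonation so that C3 stays R.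

**Step 6**
Reactants: 10 (2R)-2-methoxy-1-[2,3,4-trimethoxy-6-(methoxymethoxy)phenyl]-3-(2,4,5-trimethoxyphenyl)propan-1-one
Product: 11 2-methoxy-5-{(2R)-2-methoxy-3-oxo-3-[2,3,4-trimethoxy-6-(methoxymethoxy)phenyl]propyl}-1,4-benzoquinone
Conditions: (NH4)2Ce(NO3)6 (2.5 equiv), MeCN/H2O, 0 °C
Reagents that add atoms: water, O
Why: Oxidative demethylation by tetravalent cerium proceeds through the arene radical cation of the most electron-rich ring, the 2,4,5-trimethoxyphenyl ring B, whose para-dimethoxy pair should give the 2-methoxy-1,4-benzoquinone, while ring A is deactivated by its acyl group and the acidic medium leaves C3 alone.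

**Step 7**
Reactants: 11 2-methoxy-5-{(2R)-2-methoxy-3-oxo-3-[2,3,4-trimethoxy-6-(methoxymethoxy)phenyl]propyl}-1,4-benzoquinone
Product: 12 2-[(2R)-3-(6-hydroxy-2,3,4-trimethoxyphenyl)-2-methoxy-3-oxopropyl]-5-methoxy-1,4-benzoquinone
Conditions: CF3CO2H, CH2Cl2, 0 °C; then H2O
Reagents that add atoms: none
Why: Acid cleavage of the aryl MOM acetal is assisted by the ortho carbonyl group, and a non-nucleophilic acid is used so that no HX adds to the quinone.

**Step 8**
Reactants: 12 2-[(2R)-3-(6-hydroxy-2,3,4-trimethoxyphenyl)-2-methoxy-3-oxopropyl]-5-methoxy-1,4-benzoquinone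
Product: 14 (2R,3R)-2-(2,5-dihydroxy-4-methoxyphenyl)-3,5,6,7-tetramethoxy-2,3-dihydro-4H-chromen-4-one, via ortho-quinone methide 13 (not isolated)
Conditions: Et3N (0.3 equiv), degassed PhMe (0.005 M), Ar, dark, rt to 50 °C; then AcOH
Reagents that add atoms: none
Why: Proposed new method: the amine, relayed by the ring A phenoxide, removes a C2 proton (the γ-CH of the C5'=O enone of the quinone) and O-protonation gives the 5'-hydroxy ortho-quinone methide 13, whose methide carbon C2 is attacked by the ring A phenol oxygen while ring B rearomatises to the 2',5'-dihydroxy-4'-methoxyphenyl group, so the step is a redox-neutral isomerisation that needs no oxidant and no protecting group. The closest known reaction types are the base-mediated tautomerisation of alkyl-1,4-benzoquinones to ortho-quinone methides with capture in the same flask (chromenol formation from prenylquinones, biomimetic cascades) and the oxa-Michael addition of phenols to ortho-quinone methides; closure of a flavanone ring C in this way is not known. Ring C closes in the 6-exo-trig mode (C2 inside the new ring, C1' outside) as an oxa-1,4-addition. The new stereocenter C2 is controlled by the existing C3 center: in the half-chair transition state the C3 methoxy group and the ring B residue both lie pseudoequatorial, which gives the 2,3-trans (2R,3R) product, and because the addition is reversible through the ortho-hydroxybenzyl aryl ether the trans isomer is also the thermodynamic one. The step needs deprotonation at C2 and not at C3, and capture by oxygen faster than prototropic aromatisation to the α-methoxychalcone or quinone/hydroquinone redox exchange; the vinylogous acidity of C2–H, the substoichiometric weak base, the chelated phenol held six atoms from C2 and high dilution should secure this.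

**Compound list**

1 | 1-bromo-2,4,5-trimethoxybenzene | COc1cc(OC)c(Br)cc1OC | starting material
2 | methyl (2R)-oxirane-2-carboxylate | COC(=O)[C@H]1CO1 | starting material
3 | (2,4,5-trimethoxyphenyl)magnesium bromide | COc1cc(OC)c([Mg]Br)cc1OC | intermediate
4 | methyl (2R)-2-hydroxy-3-(2,4,5-trimethoxyphenyl)propanoate | COc1cc(OC)c(C[C@@H](O)C(=O)OC)cc1OC | intermediate
5 | methyl (2R)-2-methoxy-3-(2,4,5-trimethoxyphenyl)propanoate | COc1cc(OC)c(C[C@@H](OC)C(=O)OC)cc1OC | intermediate
6 | (2R)-N,2-dimethoxy-N-methyl-3-(2,4,5-trimethoxyphenyl)propanamide | COc1cc(OC)c(C[C@@H](OC)C(=O)N(C)OC)cc1OC | intermediate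
7 | 3,4,5-trimethoxyphenol | COc1cc(O)cc(OC)c1OC | starting material
8 | 1,2,3-trimethoxy-5-(methoxymethoxy)benzene | COCOc1cc(OC)c(OC)c(OC)c1 | intermediate
9 | [2,3,4-trimethoxy-6-(methoxymethoxy)phenyl]lithium | [Li]c1c(OCOC)cc(OC)c(OC)c1OC | intermediate
10 | (2R)-2-methoxy-1-[2,3,4-trimethoxy-6-(methoxymethoxy)phenyl]-3-(2,4,5-trimethoxyphenyl)propan-1-one | COc1cc(OC)c(C[C@@H](OC)C(=O)c2c(OCOC)cc(OC)c(OC)c2OC)cc1OC | intermediate
11 | 2-methoxy-5-{(2R)-2-methoxy-3-oxo-3-[2,3,4-trimethoxy-6-(methoxymethoxy)phenyl]propyl}-1,4-benzoquinone | COC1=CC(=O)C(C[C@@H](OC)C(=O)c2c(OCOC)cc(OC)c(OC)c2OC)=CC1=O | intermediate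
12 | 2-[(2R)-3-(6-hydroxy-2,3,4-trimethoxyphenyl)-2-methoxy-3-oxopropyl]-5-methoxy-1,4-benzoquinone | COC1=CC(=O)C(C[C@@H](OC)C(=O)c2c(O)cc(OC)c(OC)c2OC)=CC1=O | intermediate
13 | (6E)-4-hydroxy-6-[(2R)-3-(6-hydroxy-2,3,4-trimethoxyphenyl)-2-methoxy-3-oxopropylidene]-3-methoxycyclohexa-2,4-dien-1-one (drawn as the E isomer; either geometry can cyclise) | COC1=CC(=O)/C(=C/[C@@H](OC)C(=O)c2c(O)cc(OC)c(OC)c2OC)C=C1O | intermediate
14 | (2R,3R)-2-(2,5-dihydroxy-4-methoxyphenyl)-3,5,6,7-tetramethoxy-2,3-dihydro-4H-chromen-4-one | COc1cc(O)c([C@H]2Oc3cc(OC)c(OC)c(OC)c3C(=O)[C@@H]2OC)cc1O | target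

**Totals**

Total steps: 8. Longest linear sequence: 7 steps (steps 1, 2, 3, 5, 6, 7, 8); step 4 lies on the ring A branch.

**Steps most likely to fail**

1. Step 8. The ortho-quinone methide may aromatise by loss of the C3 proton, which would give the α-methoxychalcone and erase C3. The quinone and the hydroquinone product may also exchange redox state and lead to over-oxidation, or the prototropy may not start under a base mild enough to spare C3. The fallback uses known chemistry, sets out from 8 and comes back at 14. Compound 8 is lithiated as in step 5 and acylated with N-methoxy-N-methylacetamide to give the methyl ketone 1-[2,3,4-trimethoxy-6-(methoxymethoxy)phenyl]ethanone F1. Claisen–Schmidt condensation with commercial 2,4,5-trimethoxybenzaldehyde (KOH, EtOH) should give the chalcone (2E)-1-[2,3,4-trimethoxy-6-(methoxymethoxy)phenyl]-3-(2,4,5-trimethoxyphenyl)prop-2-en-1-one F2. Julia–Colonna epoxidation (poly-L-leucine, urea·H2O2, DBU, THF; the antipodal polymer if the facial sense proves opposite) should give the epoxy ketone [(2R,3S)-3-(2,4,5-trimethoxyphenyl)oxiran-2-yl][2,3,4-trimethoxy-6-(methoxymethoxy)phenyl]methanone F3. HCl in aqueous MeOH removes the MOM group, and the freed phenol opens the epoxide at the benzylic carbon to give (2R,3R)-3-hydroxy-5,6,7-trimethoxy-2-(2,4,5-trimethoxyphenyl)-2,3-dihydro-4H-chromen-4-one F4; this is trans by inversion or, if the opening ionises, by thermodynamic control from the intact C3. Me3OBF4 with 1,8-bis(dimethylamino)naphthalene methylates O3 to give (2R,3R)-3,5,6,7-tetramethoxy-2-(2,4,5-trimethoxyphenyl)-2,3-dihydro-4H-chromen-4-one F5. (NH4)2Ce(NO3)6 then converts ring B into the quinone 2-methoxy-5-[(2R,3R)-3,5,6,7-tetramethoxy-4-oxo-3,4-dihydro-2H-chromen-2-yl]-1,4-benzoquinone F6, and Na2S2O4 reduces F6 to 14.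

2. Step 6. Ring A may be oxidised in competition with ring B, or the acidic medium may remove the MOM group early, after which the free para-methoxyphenol of ring A would be over-oxidised. The fallback sets out from 10 and comes back at 12; it replaces the acetal by an acyl group that removes the donor character of the ring A oxygen. HCl in aqueous MeOH cleaves the MOM group of 10 to give the phenol (2R)-1-(6-hydroxy-2,3,4-trimethoxyphenyl)-2-methoxy-3-(2,4,5-trimethoxyphenyl)propan-1-one F7. Ac2O, pyridine and DMAP give the aryl acetate 3,4,5-trimethoxy-2-[(2R)-2-methoxy-3-(2,4,5-trimethoxyphenyl)propanoyl]phenyl acetate F8. (NH4)2Ce(NO3)6 should then oxidise only ring B to the quinone acetate 3,4,5-trimethoxy-2-[(2R)-2-methoxy-3-(4-methoxy-3,6-dioxocyclohexa-1,4-dien-1-yl)propanoyl]phenyl acetate F9, and acid methanolysis (TsOH, MeOH, 0 °C to rt) returns 12.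

3. Step 5. The hindered aryllithium may deprotonate the Weinreb amide at C3 in place of adding to it, which would cause epimerisation and incomplete acylation. The fallback sets out from 5 and comes back at 10; it uses the more electrophilic aldehyde and adds an oxidation. iBu2AlH (CH2Cl2, −78 °C) reduces 5 to the aldehyde (2R)-2-methoxy-3-(2,4,5-trimethoxyphenyl)propanal F10. Aryllithium 9, made from 8 as in step 5, adds at −78 °C to give the carbinol (2R)-2-methoxy-1-[2,3,4-trimethoxy-6-(methoxymethoxy)phenyl]-3-(2,4,5-trimethoxyphenyl)propan-1-ol F11 as a mixture of C1 epimers. Dess–Martin periodinane oxidises F11 to 10.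

**Further compounds**

F1 | step 8 | 1-[2,3,4-trimethoxy-6-(methoxymethoxy)phenyl]ethanone | CC(=O)c1c(OCOC)cc(OC)c(OC)c1OC
F2 | step 8 | (2E)-1-[2,3,4-trimethoxy-6-(methoxymethoxy)phenyl]-3-(2,4,5-trimethoxyphenyl)prop-2-en-1-one | COc1cc(OC)c(/C=C/C(=O)c2c(OCOC)cc(OC)c(OC)c2OC)cc1OC
F3 | step 8 | [(2R,3S)-3-(2,4,5-trimethoxyphenyl)oxiran-2-yl][2,3,4-trimethoxy-6-(methoxymethoxy)phenyl]methanone | COc1cc(OC)c([C@@H]2O[C@H]2C(=O)c2c(OCOC)cc(OC)c(OC)c2OC)cc1OC
F4 | step 8 | (2R,3R)-3-hydroxy-5,6,7-trimethoxy-2-(2,4,5-trimethoxyphenyl)-2,3-dihydro-4H-chromen-4-one | COc1cc(OC)c([C@H]2Oc3cc(OC)c(OC)c(OC)c3C(=O)[C@@H]2O)cc1OC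
F5 | step 8 | (2R,3R)-3,5,6,7-tetramethoxy-2-(2,4,5-trimethoxyphenyl)-2,3-dihydro-4H-chromen-4-one | COc1cc(OC)c([C@H]2Oc3cc(OC)c(OC)c(OC)c3C(=O)[C@@H]2OC)cc1OC
F6 | step 8 | 2-methoxy-5-[(2R,3R)-3,5,6,7-tetramethoxy-4-oxo-3,4-dihydro-2H-chromen-2-yl]-1,4-benzoquinone | COC1=CC(=O)C([C@H]2Oc3cc(OC)c(OC)c(OC)c3C(=O)[C@@H]2OC)=CC1=O
F7 | step 6 | (2R)-1-(6-hydroxy-2,3,4-trimethoxyphenyl)-2-methoxy-3-(2,4,5-trimethoxyphenyl)propan-1-one | COc1cc(OC)c(C[C@@H](OC)C(=O)c2c(O)cc(OC)c(OC)c2OC)cc1OC
F8 | step 6 | 3,4,5-trimethoxy-2-[(2R)-2-methoxy-3-(2,4,5-trimethoxyphenyl)propanoyl]phenyl acetate | COc1cc(OC)c(C[C@@H](OC)C(=O)c2c(OC(C)=O)cc(OC)c(OC)c2OC)cc1OC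
F9 | step 6 | 3,4,5-trimethoxy-2-[(2R)-2-methoxy-3-(4-methoxy-3,6-dioxocyclohexa-1,4-dien-1-yl)propanoyl]phenyl acetate | COC1=CC(=O)C(C[C@@H](OC)C(=O)c2c(OC(C)=O)cc(OC)c(OC)c2OC)=CC1=O
F10 | step 5 | (2R)-2-methoxy-3-(2,4,5-trimethoxyphenyl)propanal | COc1cc(OC)c(C[C@@H](OC)C=O)cc1OC
F11 | step 5 | (2R)-2-methoxy-1-[2,3,4-trimethoxy-6-(methoxymethoxy)phenyl]-3-(2,4,5-trimethoxyphenyl)propan-1-ol (both C1 epimers) | COc1cc(OC)c(C[C@@H](OC)C(O)c2c(OCOC)cc(OC)c(OC)c2OC)cc1OC
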